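**Retrosynthetic overview**

- Target 20 is ArA–C1H=C2H–C3H(C4H3)–ArB, where ArA and ArB are the same 7-methoxy-2,2-dimethyl-2H-chromen-6-yl unit (a benzene ring fused to a 2H-pyran ring). Without the C4 methyl group the chain is a 1,3-diarylallyl fragment whose termini C1 and C3 are enantiotopic; the strategy rests on this.
- Key disconnection: the C3–C4 bond, made by nickel/chiral diphosphine-catalysed substitution of the racemic allylic methyl ether 18 with MeMgBr 19, which sets the (S) centre stereoconvergently.
- Ether 18 comes from chalcone 15 by Luche reduction and O-methylation; 15 comes from Claisen–Schmidt condensation (C1=C2 bond) of methyl ketone 13 with aldehyde 9.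
- Both 9 and 13 come from bromochromene 5: 9 by bromine–lithium exchange and formylation, 13 through the aryl Grignard reagent and a Weinreb amide.
- Ring order: the 2H-pyran ring of 5 is the only ring built (step 1, on the benzene ring of phenol 1) and serves both halves; no ring is formed later.

Key step: step 7

Assumption: which chiraphos antipode gives the (S) product on this ortho-alkoxy diaryl system is not treated as known. The route is written for whichever one does, to be established by the first run.

**Route**

Step 1
Reactants: 1 4-bromo-3-methoxyphenol; 2 3-methylbut-2-enal (prenal)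
Product: 5 6-bromo-7-methoxy-2,2-dimethyl-2H-chromene, via benzodioxaborin 3 (not isolated), via quinone methide 4 (not isolated)
Conditions: PhB(OH)2 (1 equiv), AcOH (cat.), toluene, reflux, Dean–Stark
Reagents that add atoms: none
Why: Phenylboronic acid-templated ortho-hydroxyalkylation gives benzodioxaborin 3, which fragments on heating to ortho-quinone methide 4 and closes by oxa-6π electrocyclisation; C–C bond formation is expected at C6 of the phenol (para to OMe) because the para position carries bromine and C2 is flanked by two oxygen substituents.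

Step 2
Reactants: 5 6-bromo-7-methoxy-2,2-dimethyl-2H-chromene; 6 N,N-dimethylformamide
Product: 9 7-methoxy-2,2-dimethyl-2H-chromene-6-carbaldehyde, via aryllithium 7 (not isolated), via lithium hemiaminal alkoxide 8 (not isolated)
Conditions: n-BuLi, THF, −78 °C; DMF, −78 to 0 °C; then H2O
Reagents that add atoms: none
Why: Bromine–lithium exchange at −78 °C is much faster than any addition to the chromene alkene, the ortho-methoxy group stabilises aryllithium 7, and formylation with DMF (Bouveault-type) stops at hemiaminal alkoxide 8 until aqueous work-up releases the aldehyde.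

Step 3
Reactants: 5 6-bromo-7-methoxy-2,2-dimethyl-2H-chromene; 10 N-methoxy-N-methylacetamide
Product: 13 1-(7-methoxy-2,2-dimethyl-2H-chromen-6-yl)ethan-1-one (the 6-acetylchromene), via arylmagnesium bromide 11 (not isolated), via bromomagnesium aminal alkoxide 12 (not isolated)
Conditions: Mg turnings (I2 crystal), THF, 50 °C; amide 10, 0 °C to rt; then H2O
Reagents that add atoms: none
Why: Direct magnesium insertion into the aryl C–Br bond gives Grignard reagent 11, to which the chromene alkene and ring ether are inert, and its addition to amide 10 is a Weinreb ketone synthesis in which the magnesium-chelated tetrahedral adduct 12 prevents a second addition and gives the methyl ketone on work-up.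

Step 4
Reactants: 13 1-(7-methoxy-2,2-dimethyl-2H-chromen-6-yl)ethan-1-one; 9 7-methoxy-2,2-dimethyl-2H-chromene-6-carbaldehyde
Product: 15 (2E)-1,3-bis(7-methoxy-2,2-dimethyl-2H-chromen-6-yl)prop-2-en-1-one, via aldol 14 (not isolated)
Conditions: KOH, EtOH/H2O, rt to 40 °C
Reagents that add atoms: none
Why: Claisen–Schmidt condensation; aldehyde 9 has no α-hydrogen, so the enolate of 13 adds once to give aldol 14, which loses water by E1cB elimination to the conjugated (E)-enone.

Step 5
Reactants: 15 (2E)-1,3-bis(7-methoxy-2,2-dimethyl-2H-chromen-6-yl)prop-2-en-1-one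
Product: 16 racemic (2E)-1,3-bis(7-methoxy-2,2-dimethyl-2H-chromen-6-yl)prop-2-en-1-ol
Conditions: NaBH4, CeCl3·7H2O, MeOH/THF, −20 to 0 °C; aq. NaHCO3 quench
Reagents that add atoms: none
Why: Luche reduction delivers hydride to the carbonyl carbon only (1,2-reduction) and leaves the enone and chromene alkenes intact; the carbinol centre forms as a racemate, which is all the stereoconvergent key step needs.

Step 6
Reactants: 16 racemic (2E)-1,3-bis(7-methoxy-2,2-dimethyl-2H-chromen-6-yl)prop-2-en-1-ol
Product: 18 racemic 6,6'-[(1E)-3-methoxyprop-1-ene-1,3-diyl]bis(7-methoxy-2,2-dimethyl-2H-chromene), via sodium alkoxide 17 (not isolated)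
Conditions: NaH, MeI, THF, 0 °C to rt; chromatography on Et3N-deactivated silica
Reagents that add atoms: iodomethane, CI
Why: Williamson ether synthesis under basic conditions, chosen so that the easily ionised bis(dialkoxyaryl)allyl system does not meet acid; the centre stays racemic.

Step 7
Reactants: 18 racemic 6,6'-[(1E)-3-methoxyprop-1-ene-1,3-diyl]bis(7-methoxy-2,2-dimethyl-2H-chromene); 19 methylmagnesium bromide
Product: 20 (3S,1E)-6,6'-(but-1-ene-1,3-diyl)bis(7-methoxy-2,2-dimethyl-2H-chromene), the target
Conditions: NiCl2(chiraphos) (5 mol %, of the handedness required for the (S) product; chiraphos = Ph2PCH(CH3)CH(CH3)PPh2), MeMgBr (3 equiv), Et2O, 0 °C to rt; then H2O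
Reagents that add atoms: none
Why: The Grignard reagent reduces the divalent nickel precatalyst to zerovalent nickel–chiraphos, which binds the C1=C2 alkene of either enantiomer of 18 and expels methoxide (assisted by magnesium) to give one and the same syn,syn-η3-1,3-bis(chromenyl)allyl nickel cation, so the racemic centre is erased and the process is stereoconvergent. Transmetalation from MeMgBr gives an allyl(methyl)nickel species, and inner-sphere reductive elimination forms the C3–C4 bond and returns zerovalent nickel; methyl has no β-hydrogen, so no hydride pathway competes. The closest known reaction type is the NiCl2–chiral diphosphine-catalysed enantioselective coupling of racemic 1,3-diphenylallyl ethers with alkyl Grignard reagents, applied here to a diaryl ether of the same class. No ring is closed; the only new stereocentre, C3, is set by the C2-symmetric ligand, whose phenyl groups should make reductive elimination faster at one of the two enantiotopic allyl termini. The step needs terminus (enantio) selection, which rests on the ligand alone because the identical aryl groups make attack at either end the same constitution, and (E) geometry, which follows from the syn,syn allyl. Chemoselectivity over the ring O1–C2 allylic ethers and the aryl–OMe bonds is expected because the acyclic, doubly aryl-stabilised ether ionises far more easily, while each ring C2–O1 bond lies near the nodal plane of its C3=C4 π bond and is shielded by the gem-dimethyl group.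

**Compound list**

1 | 4-bromo-3-methoxyphenol | COc1cc(O)ccc1Br | starting material
2 | 3-methylbut-2-enal (prenal) | CC(C)=CC=O | starting material
3 | racemic 6-bromo-7-methoxy-4-(2-methylprop-1-en-1-yl)-2-phenyl-4H-1,3,2-benzodioxaborinine | COc1cc2OB(c3ccccc3)OC(C=C(C)C)c2cc1Br | intermediate
4 | (6Z)-4-bromo-3-methoxy-6-(3-methylbut-2-en-1-ylidene)cyclohexa-2,4-dien-1-one | O=C1C=C(OC)C(Br)=C/C1=C/C=C(C)C | intermediate
5 | 6-bromo-7-methoxy-2,2-dimethyl-2H-chromene | COc1cc2OC(C)(C)C=Cc2cc1Br | intermediate
6 | N,N-dimethylformamide | CN(C)C=O | starting material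
7 | (7-methoxy-2,2-dimethyl-2H-chromen-6-yl)lithium | [Li]c1cc2C=CC(C)(C)Oc2cc1OC | intermediate
8 | racemic lithium (dimethylamino)(7-methoxy-2,2-dimethyl-2H-chromen-6-yl)methanolate | COc1cc2OC(C)(C)C=Cc2cc1C(O[Li])N(C)C | intermediate
9 | 7-methoxy-2,2-dimethyl-2H-chromene-6-carbaldehyde | COc1cc2OC(C)(C)C=Cc2cc1C=O | intermediate
10 | N-methoxy-N-methylacetamide | CON(C)C(C)=O | starting material
11 | (7-methoxy-2,2-dimethyl-2H-chromen-6-yl)magnesium bromide | Br[Mg]c1cc2C=CC(C)(C)Oc2cc1OC | intermediate
12 | racemic bromomagnesium 1-[methoxy(methyl)amino]-1-(7-methoxy-2,2-dimethyl-2H-chromen-6-yl)ethan-1-olate | COc1cc2OC(C)(C)C=Cc2cc1C(C)(O[Mg]Br)N(C)OC | intermediate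
13 | 1-(7-methoxy-2,2-dimethyl-2H-chromen-6-yl)ethan-1-one | COc1cc2OC(C)(C)C=Cc2cc1C(C)=O | intermediate
14 | racemic 3-hydroxy-1,3-bis(7-methoxy-2,2-dimethyl-2H-chromen-6-yl)propan-1-one | COc1cc2OC(C)(C)C=Cc2cc1C(=O)CC(O)c1cc2C=CC(C)(C)Oc2cc1OC | intermediate
15 | (2E)-1,3-bis(7-methoxy-2,2-dimethyl-2H-chromen-6-yl)prop-2-en-1-one | COc1cc2OC(C)(C)C=Cc2cc1C(=O)/C=C/c1cc2C=CC(C)(C)Oc2cc1OC | intermediate
16 | racemic (2E)-1,3-bis(7-methoxy-2,2-dimethyl-2H-chromen-6-yl)prop-2-en-1-ol | COc1cc2OC(C)(C)C=Cc2cc1C(O)/C=C/c1cc2C=CC(C)(C)Oc2cc1OC | intermediate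
17 | racemic sodium (2E)-1,3-bis(7-methoxy-2,2-dimethyl-2H-chromen-6-yl)prop-2-en-1-olate | COc1cc2OC(C)(C)C=Cc2cc1C(O[Na])/C=C/c1cc2C=CC(C)(C)Oc2cc1OC | intermediate
18 | racemic 6,6'-[(1E)-3-methoxyprop-1-ene-1,3-diyl]bis(7-methoxy-2,2-dimethyl-2H-chromene) | COC(/C=C/c1cc2C=CC(C)(C)Oc2cc1OC)c1cc2C=CC(C)(C)Oc2cc1OC | intermediate
19 | methylmagnesium bromide | C[Mg]Br | starting material
20 | (3S,1E)-6,6'-(but-1-ene-1,3-diyl)bis(7-methoxy-2,2-dimethyl-2H-chromene) | COc1cc2c(cc1/C=C/[C@H](C)c1cc3c(cc1OC)OC(C)(C)C=C3)C=CC(C)(C)O2 | target

**Step count and risks**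

Total step count: 7. Longest linear sequence: 6 (steps 1, 2 or 3, 4, 5, 6, 7).

Steps most likely to fail:

1. Step 7. The ligand may discriminate poorly between the two enantiotopic allyl termini, because both carry ortho-methoxy aryl groups that can coordinate magnesium or nickel; slow methyl transfer could also let the allyl nickel homocouple. Fallback (sets out from aldehyde 9 and bromide 5, comes back at target 20): the stereocentre is made by reagent-controlled ketone reduction and carried over by a stereospecific arylation, so the aryl–C3 bond is formed instead of the methyl–C3 bond. Aldehyde 9 is condensed with acetone (aq. NaOH, acetone, rt) to (3E)-4-(7-methoxy-2,2-dimethyl-2H-chromen-6-yl)but-3-en-2-one F1. CBS reduction ((S)-Me-CBS oxazaborolidine, catecholborane, toluene, −78 °C; the styryl group acts as the large substituent) should give (2R,3E)-4-(7-methoxy-2,2-dimethyl-2H-chromen-6-yl)but-3-en-2-ol F2. Pivaloyl chloride, pyridine and DMAP in CH2Cl2 at 0 °C give (2R,3E)-4-(7-methoxy-2,2-dimethyl-2H-chromen-6-yl)but-3-en-2-yl pivalate F3, kept cold and base-washed because it can ionise. Separately, bromide 5 is lithiated (n-BuLi, THF, −78 °C), trapped with B(OiPr)3 and hydrolysed with aq. NH4Cl to (7-methoxy-2,2-dimethyl-2H-chromen-6-yl)boronic acid F4, which is dried azeotropically to 2,4,6-tris(7-methoxy-2,2-dimethyl-2H-chromen-6-yl)boroxine F5. Enantiospecific nickel-catalysed coupling of F3 with F5 (Ni(cod)2 as the zerovalent nickel source, BnPPh2, NaOMe, THF, rt) is expected to arylate the methyl-bearing carbon with inversion, keeping the styrene conjugation, and so convert the (R) pivalate into (S)-20.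

2. Step 1. The templated C–C bond formation may go to the wrong ortho position or stall while prenal oligomerises, and the product chromene may dimerise on prolonged heating with acid. Fallback (sets out from phenol 1, comes back at bromochromene 5): the pyran ring is built by acylation. Phenol 1 and 3-methylbut-2-enoic acid in P2O5/MeSO3H at 70 °C should undergo Friedel–Crafts acylation para to the methoxy group and oxa-Michael closure to 6-bromo-7-methoxy-2,2-dimethylchroman-4-one F6. NaBH4 in MeOH at 0 °C gives racemic 6-bromo-7-methoxy-2,2-dimethylchroman-4-ol F7, and brief dehydration (p-TsOH cat., toluene, 80 °C) gives 5.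

3. Step 6. Alkoxide 17 may undergo a base-induced 1,3-hydrogen shift to the saturated ketone before methylation is complete, and the alcohol or ether may ionise and oligomerise on work-up. Fallback (sets out from alcohol 16, comes back at ether 18): SN1 methanolysis in place of alkoxide alkylation. Stirring 16 with catalytic pyridinium p-toluenesulfonate in MeOH at rt, then neutralising with Et3N, should give 18 through the symmetric diarylallyl cation, which methanol captures to the same ether at either terminus; no alkoxide is formed.

**Further compounds**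

F1 | step 7 | (3E)-4-(7-methoxy-2,2-dimethyl-2H-chromen-6-yl)but-3-en-2-one | COc1cc2OC(C)(C)C=Cc2cc1/C=C/C(C)=O
F2 | step 7 | (2R,3E)-4-(7-methoxy-2,2-dimethyl-2H-chromen-6-yl)but-3-en-2-ol | C[C@@H](O)/C=C/c1cc2C=CC(C)(C)Oc2cc1OC
F3 | step 7 | (2R,3E)-4-(7-methoxy-2,2-dimethyl-2H-chromen-6-yl)but-3-en-2-yl 2,2-dimethylpropanoate | C[C@@H](OC(=O)C(C)(C)C)/C=C/c1cc2C=CC(C)(C)Oc2cc1OC
F4 | step 7 | (7-methoxy-2,2-dimethyl-2H-chromen-6-yl)boronic acid | COc1cc2OC(C)(C)C=Cc2cc1B(O)O
F5 | step 7 | 2,4,6-tris(7-methoxy-2,2-dimethyl-2H-chromen-6-yl)-1,3,5,2,4,6-trioxatriborinane | COc1cc2OC(C)(C)C=Cc2cc1B1OB(c2cc3C=CC(C)(C)Oc3cc2OC)OB(c2cc3C=CC(C)(C)Oc3cc2OC)O1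
F6 | step 1 | 6-bromo-7-methoxy-2,2-dimethylchroman-4-one | COc1cc2OC(C)(C)CC(=O)c2cc1Br
F7 | step 1 | racemic 6-bromo-7-methoxy-2,2-dimethylchroman-4-ol | COc1cc2OC(C)(C)CC(O)c2cc1Br
F0 | step 6 | none | none
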